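**Assumption:** an (R)-selective ketoreductase for ketone 4 is taken from a commercial KRED screening panel (both enantiopreferences are sold), and ee is checked by chiral HPLC or Mosher ester before going on.

**Target check:** the SMILES decodes to methyl 4-[(2R,5S)-5-[(3E,11E)-12-bromododeca-3,11-dien-1-yn-1-yl]tetrahydrofuran-2-yl]butanoate, a trans-2,5-disubstituted THF.

## Retrosynthetic overview

1. Cut the C(sp)–C(sp2) enyne bond (Sonogashira): THF-alkyne 9 plus (1E,9E)-1-bromo-10-iododeca-1,9-diene 14, with the C–I bond reacting and C–Br a spectator.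
2. Alkyne 9 comes from the THF-CH2OH compound 7 by oxidation and one-carbon homologation.
3. The only ring, the trans-THF, is formed by cobalt-catalysed aerobic oxidative cyclisation of (R)-5-hydroxy-8-enoate 5; the C5 carbinol controls the new ring stereocentre.
4. The C5 carbinol comes from ketoreductase reduction of prochiral keto ester 4, made from mono-tert-butyl glutarate and butenyl Grignard via a Weinreb amide.
5. Diene 14 comes from non-8-yn-1-ol by two hydrozirconation–halogenations, which fix both E-alkenes.

## Route

**Step 1**
Reactants: 1, 5-(tert-butoxy)-5-oxopentanoic acid (mono-tert-butyl glutarate)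
Product: 2, tert-butyl 5-[methoxy(methyl)amino]-5-oxopentanoate
Conditions: MeNHOMe·HCl, EDC·HCl, HOBt, i-Pr2NEt, CH2Cl2, 0 °C → rt
Reagents that add atoms: N,O-dimethylhydroxylamine hydrochloride, CNOC.Cl
Why: Standard carbodiimide amide coupling gives the Weinreb amide, and the tert-butyl ester is untouched.

**Step 2**
Reactants: 2, the Weinreb amide; 3, but-3-en-1-ylmagnesium bromide
Product: 4, tert-butyl 5-oxonon-8-enoate
Conditions: 3 (1.3 equiv), THF, 0 °C; aq. NH4Cl
Reagents that add atoms: but-3-en-1-ylmagnesium bromide, C=CCC[Mg]Br
Why: Weinreb ketone synthesis; the chelated tetrahedral intermediate stops over-addition, and the hindered tert-butyl ester is inert to the Grignard at 0 °C.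

**Step 3**
Reactants: 4, tert-butyl 5-oxonon-8-enoate
Product: 5, tert-butyl (5R)-5-hydroxynon-8-enoate
Conditions: (R)-selective ketoreductase (KRED), NADP+ (cat.), glucose dehydrogenase / D-glucose, KPi buffer pH 7.0, 10% DMSO, 30 °C
Reagents that add atoms: none
Why: Enzymatic asymmetric ketone reduction; the ketoreductase delivers NADPH hydride to one enantiotopic face of the prochiral ketone and sets C5 as R. The tert-butyl ester suppresses δ-lactonisation and resists stray esterase activity.

**Step 4**
Reactants: 5, tert-butyl (5R)-5-hydroxynon-8-enoate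
Product: 6, tert-butyl 4-[(2R,5S)-5-(hydroxymethyl)tetrahydrofuran-2-yl]butanoate (trans)
Conditions: Co(nmp)2 (10 mol %; Co(modp)2 also suitable), t-BuOOH (10 mol %), O2 (1 atm), i-PrOH, 55 °C
Reagents that add atoms: dioxygen, O=O
Why: Mukaiyama aerobic oxidative cyclisation; 5-exo closure of the cobalt alkoxide onto the alkene typically gives the 2,5-trans ring with >95:5 selectivity, and the exocyclic radical is trapped by O2 to give CH2OH. The C5 C–O bond is not broken, so that centre is retained and it controls the new ring centre.

**Step 5**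
Reactants: 6, the tert-butyl ester
Product: 7, methyl 4-[(2R,5S)-5-(hydroxymethyl)tetrahydrofuran-2-yl]butanoate
Conditions: AcCl (3 equiv) premixed in MeOH (anhydrous HCl), 0 °C → 40 °C
Reagents that add atoms: methanol, CO
Why: Acid-mediated tert-butyl ester cleavage followed by in-situ Fischer esterification; this is safe now because the former C5 hydroxyl is tied up as the ring ether and cannot lactonise.

**Step 6**
Reactants: 7, the THF-methanol
Product: 8, methyl 4-[(2R,5S)-5-formyltetrahydrofuran-2-yl]butanoate
Conditions: Dess–Martin periodinane, NaHCO3, CH2Cl2, 0 °C → rt; used crude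
Reagents that add atoms: none
Why: Buffered Dess–Martin oxidation gives the α-alkoxy aldehyde under near-neutral conditions without epimerisation or over-oxidation.

**Step 7**
Reactants: 8, the THF-aldehyde
Product: 9, methyl 4-[(2R,5S)-5-ethynyltetrahydrofuran-2-yl]butanoate
Conditions: dimethyl (1-diazo-2-oxopropyl)phosphonate, K2CO3, MeOH, 0 °C → rt
Reagents that add atoms: Ohira–Bestmann reagent, COP(=O)(OC)C(=[N+]=[N-])C(C)=O (supplies the terminal alkyne carbon)
Why: Ohira–Bestmann (Seyferth–Gilbert) homologation; addition of the diazophosphonate anion is faster than enolisation at 0 °C, so the trans configuration is kept, and the methyl ester is degenerate in K2CO3/MeOH.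

**Step 8**
Reactants: 10, non-8-yn-1-ol
Product: 11, (E)-9-bromonon-8-en-1-ol
Conditions: Cp2Zr(H)Cl (2.5 equiv), THF, rt; then NBS, 0 °C
Reagents that add atoms: N-bromosuccinimide, BrN1C(=O)CCC1=O
Why: Schwartz hydrozirconation is a syn, anti-Markovnikov addition (the first equivalent is consumed by the OH), and bromodezirconation goes with retention to give only the E-bromoalkene.

**Step 9**
Reactants: 11, (E)-9-bromonon-8-en-1-ol
Product: 12, (E)-9-bromonon-8-enal
Conditions: Dess–Martin periodinane, NaHCO3, CH2Cl2, rt
Reagents that add atoms: none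
Why: Dess–Martin oxidation of the primary alcohol; the vinyl bromide is inert.

**Step 10**
Reactants: 12, (E)-9-bromonon-8-enal
Product: 13, (E)-1-bromodec-1-en-9-yne
Conditions: dimethyl (1-diazo-2-oxopropyl)phosphonate, K2CO3, MeOH, 0 °C → rt
Reagents that add atoms: Ohira–Bestmann reagent, COP(=O)(OC)C(=[N+]=[N-])C(C)=O
Why: Ohira–Bestmann homologation of an unhindered aldehyde; the E-vinyl bromide tolerates K2CO3/MeOH.

**Step 11**
Reactants: 13, (E)-1-bromodec-1-en-9-yne
Product: 14, (1E,9E)-1-bromo-10-iododeca-1,9-diene
Conditions: Cp2Zr(H)Cl (1.2 equiv), THF, rt, dark; then I2, 0 °C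
Reagents that add atoms: iodine, II
Why: Hydrozirconation–iodination; the terminal alkyne reacts much faster than the 1,2-disubstituted bromoalkene, and syn addition plus iodinolysis with retention gives the E-iodide.

**Step 12**
Reactants: 9, the THF-alkyne; 14, the bromo-iodo-diene (1.3 equiv)
Product: 15, Mutafuran C
Conditions: Pd(PPh3)4 (5 mol %), CuI (10 mol %), i-Pr2NH, THF, rt, degassed; slow addition of 9 to 14
Reagents that add atoms: none beyond 9 and 14
Why: Sonogashira coupling; oxidative addition into the vinyl C–I bond is far faster than into C–Br at room temperature, and the excess of 14 ensures the alkyne is consumed at iodine. Alkene geometry is retained and no stereocentre is touched.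

## Compound list

1 | 5-(tert-butoxy)-5-oxopentanoic acid | CC(C)(C)OC(=O)CCCC(=O)O | starting material
2 | tert-butyl 5-[methoxy(methyl)amino]-5-oxopentanoate | CC(C)(C)OC(=O)CCCC(=O)N(C)OC | intermediate
3 | but-3-en-1-ylmagnesium bromide (commercial THF solution) | C=CCC[Mg]Br | starting material
4 | tert-butyl 5-oxonon-8-enoate | CC(C)(C)OC(=O)CCCC(=O)CCC=C | intermediate
5 | tert-butyl (5R)-5-hydroxynon-8-enoate | CC(C)(C)OC(=O)CCC[C@@H](O)CCC=C | intermediate
6 | tert-butyl 4-[(2R,5S)-5-(hydroxymethyl)tetrahydrofuran-2-yl]butanoate | CC(C)(C)OC(=O)CCC[C@@H]1CC[C@@H](CO)O1 | intermediate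
7 | methyl 4-[(2R,5S)-5-(hydroxymethyl)tetrahydrofuran-2-yl]butanoate | COC(=O)CCC[C@@H]1CC[C@@H](CO)O1 | intermediate
8 | methyl 4-[(2R,5S)-5-formyltetrahydrofuran-2-yl]butanoate | COC(=O)CCC[C@@H]1CC[C@@H](C=O)O1 | intermediate
9 | methyl 4-[(2R,5S)-5-ethynyltetrahydrofuran-2-yl]butanoate | COC(=O)CCC[C@@H]1CC[C@@H](C#C)O1 | intermediate
10 | non-8-yn-1-ol | OCCCCCCCC#C | starting material
11 | (E)-9-bromonon-8-en-1-ol | OCCCCCCC/C=C/Br | intermediate
12 | (E)-9-bromonon-8-enal | O=CCCCCCC/C=C/Br | intermediate
13 | (E)-1-bromodec-1-en-9-yne | C#CCCCCCC/C=C/Br | intermediate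
14 | (1E,9E)-1-bromo-10-iododeca-1,9-diene | I/C=C/CCCCCC/C=C/Br | intermediate
15 | Mutafuran C, methyl 4-[(2R,5S)-5-[(3E,11E)-12-bromododeca-3,11-dien-1-yn-1-yl]tetrahydrofuran-2-yl]butanoate | COC(=O)CCC[C@@H]1CC[C@@H](C#C/C=C/CCCCCC/C=C/Br)O1 | target

## Summary

Total steps: 12.
Longest linear sequence: 8 (steps 1–7, then 12); the side chain is a 4-step branch (steps 8–11).

Three steps most likely to fail:

1. **Step 3 (ketoreductase reduction).** The two ketone substituents are similar in size, so no panel enzyme may give high ee. Fallback: set the carbinol on a better-differentiated substrate. Reduce 1-chlorohex-5-en-2-one with a KRED to (S)-1-chlorohex-5-en-2-ol, close it to (S)-2-(but-3-enyl)oxirane, and open the epoxide at CH2 with a copper-catalysed three-carbon Grignard carrying a masked carboxyl (for example the Grignard of 2-(2-bromoethyl)-1,3-dioxolane). The acetal is later oxidised to the methyl ester.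

2. **Step 7 (aldehyde to alkyne).** The α-alkoxy aldehyde may epimerise under K2CO3/MeOH and erode the trans ratio. Fallback: avoid the aldehyde altogether. Build an acyclic precursor that already carries the alkyne as a propargylic carbinol (set by asymmetric ynone reduction) and close the THF by intramolecular SN2 displacement of a C5 sulfonate with inversion.

3. **Step 12 (Sonogashira, I versus Br).** Some coupling at the vinyl bromide, or Glaser dimerisation, could occur. Fallback: couple 9 with (E)-9-iodonon-8-en-1-ol (from 10 by hydrozirconation–iodination), oxidise the primary alcohol to the aldehyde, and install the E-bromoalkene last by Takai–Utimoto olefination (CHBr3/CrBr2).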